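The ketone carbon, lactone C4, lactone C3 and the benzylic CH2 of the target form a four-carbon chain, a γ-aryl ketone. Closed on itself, this chain is a 1-arylcyclobutanol. Everything rests on cutting the aryl–CH2 bond: a mirror-symmetric cyclobutanol that carries OBn and CO2Me on the far ring carbon is opened by a chiral palladium catalyst in the presence of an aryl bromide. This single operation forms the aryl–CH2 bond, unmasks the aroyl ketone and fixes the fully substituted carbinol C3 by desymmetrisation. The same bromide supplies both guaiacyl rings. Hydroxymethylation of the ketone α-carbon then closes the butyrolactone ring and sets C4, and hydrogenolysis ends the route.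

Key step: step 4

Assumption: the sense of induction of the ferrocenyl P,N ligand on cyclobutanol 6 cannot be derived from first principles, so the ligand antipode that leads to (S)-7 is used, and the one written in step 4 stands for that choice.

Step 1
Reactants: 1 1-(benzyloxy)-4-bromo-2-methoxybenzene; 2 methyl 3-oxocyclobutane-1-carboxylate
Product: 4 methyl 3-[4-(benzyloxy)-3-methoxyphenyl]-3-hydroxycyclobutane-1-carboxylate (cis/trans mixture), via arylmagnesium bromide 3 (not isolated)
Conditions: Mg turnings, THF, 40 °C; then 2, THF, −78 °C; aq. NH4Cl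
Reagents that add atoms: none
Why: Grignard addition, in which the strained cyclobutanone carbonyl is far more electrophilic than the ester at −78 °C; the ratio of ring isomers does not matter because the ester-bearing carbon is planarised in step 2.

Step 2
Reactants: 4 methyl 3-[4-(benzyloxy)-3-methoxyphenyl]-3-hydroxycyclobutane-1-carboxylate
Product: 5 methyl cis-1,3-dihydroxy-3-[4-(benzyloxy)-3-methoxyphenyl]cyclobutane-1-carboxylate (both hydroxyl groups on the same ring face; achiral)
Conditions: LiN(iPr)2 (2.3 equiv), THF, −78 °C; 2-(phenylsulfonyl)-3-phenyloxaziridine, −78 °C; AcOH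
Reagents that add atoms: 2-(phenylsulfonyl)-3-phenyloxaziridine, O=S(=O)(c1ccccc1)N1OC1c1ccccc1
Why: Enolate hydroxylation with an N-sulfonyloxaziridine, in which the alkoxide–enolate dianion is planar at the ester-bearing carbon and the oxidant should approach across the ring from the face of the small lithium alkoxide rather than that of the aryl group, placing the two oxygen atoms cis while the mirror plane through C1 and C3 is kept.

Step 3
Reactants: 5 methyl cis-1,3-dihydroxy-3-[4-(benzyloxy)-3-methoxyphenyl]cyclobutane-1-carboxylate
Product: 6 methyl cis-1-(benzyloxy)-3-hydroxy-3-[4-(benzyloxy)-3-methoxyphenyl]cyclobutane-1-carboxylate (OBn and OH on the same ring face; achiral)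
Conditions: NaH (1.0 equiv), BnBr (1.05 equiv), Bu4NI (cat.), THF/DMF, −10 to 0 °C
Reagents that add atoms: benzyl bromide, BrCc1ccccc1
Why: Williamson ether synthesis with one equivalent of base, in which the hydroxyl α to the ester is the more acidic and less shielded of the two tertiary alcohols and is alkylated first; the ether later prevents a second palladium alkoxide and blocks retro-aldol loss of configuration.

Step 4
Reactants: 6 methyl cis-1-(benzyloxy)-3-hydroxy-3-[4-(benzyloxy)-3-methoxyphenyl]cyclobutane-1-carboxylate; 1 1-(benzyloxy)-4-bromo-2-methoxybenzene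
Product: 7 methyl (2S)-2-(benzyloxy)-2-[4-(benzyloxy)-3-methoxybenzyl]-4-[4-(benzyloxy)-3-methoxyphenyl]-4-oxobutanoate
Conditions: Pd(OAc)2 (5 mol %), (R)-N,N-dimethyl-1-[(S)-2-(diphenylphosphino)ferrocenyl]ethylamine (10 mol %), 1 (1.05 equiv), Cs2CO3 (1.5 equiv), toluene, 50 °C
Reagents that add atoms: none
Why: Oxidative addition of 1 to zerovalent palladium and exchange of bromide for the caesium alkoxide of 6 give an aryl(alkoxo) complex of divalent palladium, whose strain-driven β-carbon elimination cleaves one of the two enantiotopic C(OH)–CH2 ring bonds, releases the aryl ketone and leaves a primary alkylpalladium that reductively eliminates with the aryl ligand to form the aryl–CH2 bond. The closest known reaction type is the palladium-catalysed enantioselective arylative ring opening of prochiral tert-cyclobutanols with aryl bromides to γ-aryl ketones. No ring is closed; the four-membered ring is opened. The only new stereocenter, the benzyloxy-bearing quaternary carbon (later lactone C3), arises by desymmetrisation and is controlled by the chiral P,N ligand, which chooses between the two ring bonds on either side of the mirror plane, so the outcome does not depend on a size difference between OBn and CO2Me. The step needs chemoselectivity against β-hydride elimination, β-alkoxide elimination, cleavage at the other carbinol and α-arylation of 7: the carbon next to palladium is quaternary and has no β-hydrogen, benzyloxide is a poor leaving group, the second oxygen is an ether so only one palladium alkoxide can form, and the ketone α-CH2 of 7 is neopentylic.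

Step 5
Reactants: 7 methyl (2S)-2-(benzyloxy)-2-[4-(benzyloxy)-3-methoxybenzyl]-4-[4-(benzyloxy)-3-methoxyphenyl]-4-oxobutanoate
Product: 9 (3S,4S)-3-(benzyloxy)-4-[4-(benzyloxy)-3-methoxybenzoyl]-3-[4-(benzyloxy)-3-methoxybenzyl]oxolan-2-one, via hydroxymethyl ketone 8 (not isolated)
Conditions: LiN(SiMe3)2 (1.1 equiv), THF, −78 °C; HCHO (gas from cracked paraformaldehyde), −78 to −40 °C; AcOH; then PPTS (cat.), toluene, 50 °C
Reagents that add atoms: formaldehyde, C=O
Why: Crossed aldol addition to formaldehyde followed by 5-exo-trig lactonisation onto the methyl ester, in which lithium chelation between the enolate oxygen and the benzyloxy oxygen exposes the face anti to the arylmethyl group and so gives the (4S) centre with aroyl trans to arylmethyl, the arrangement also favoured at equilibrium because C4 is α to the ketone.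

Step 6
Reactants: 9 (3S,4S)-3-(benzyloxy)-4-[4-(benzyloxy)-3-methoxybenzoyl]-3-[4-(benzyloxy)-3-methoxybenzyl]oxolan-2-one
Product: 10 (3S,4S)-3-hydroxy-4-(4-hydroxy-3-methoxybenzoyl)-3-(4-hydroxy-3-methoxybenzyl)oxolan-2-one
Conditions: H2 (1 atm), Pd(OH)2/C, EtOAc/EtOH, rt
Reagents that add atoms: none
Why: Catalytic hydrogenolysis should cleave the two aryl benzyl ethers and the tertiary alkyl benzyl ether under neutral conditions that leave the electron-rich aryl ketone, the lactone and both stereocenters untouched.

Compound list
1 | 1-(benzyloxy)-4-bromo-2-methoxybenzene | COc1cc(Br)ccc1OCc1ccccc1 | starting material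
2 | methyl 3-oxocyclobutane-1-carboxylate | COC(=O)C1CC(=O)C1 | starting material
3 | [4-(benzyloxy)-3-methoxyphenyl]magnesium bromide | COc1cc([Mg]Br)ccc1OCc1ccccc1 | intermediate
4 | methyl 3-[4-(benzyloxy)-3-methoxyphenyl]-3-hydroxycyclobutane-1-carboxylate (cis/trans mixture, configuration not drawn) | COC(=O)C1CC(O)(c2ccc(OCc3ccccc3)c(OC)c2)C1 | intermediate
5 | methyl cis-1,3-dihydroxy-3-[4-(benzyloxy)-3-methoxyphenyl]cyclobutane-1-carboxylate | COC(=O)[C@]1(O)C[C@](O)(c2ccc(OCc3ccccc3)c(OC)c2)C1 | intermediate
6 | methyl cis-1-(benzyloxy)-3-hydroxy-3-[4-(benzyloxy)-3-methoxyphenyl]cyclobutane-1-carboxylate | COC(=O)[C@]1(OCc2ccccc2)C[C@](O)(c2ccc(OCc3ccccc3)c(OC)c2)C1 | intermediate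
7 | methyl (2S)-2-(benzyloxy)-2-[4-(benzyloxy)-3-methoxybenzyl]-4-[4-(benzyloxy)-3-methoxyphenyl]-4-oxobutanoate | COc1cc(C[C@@](CC(=O)c2ccc(OCc3ccccc3)c(OC)c2)(OCc2ccccc2)C(=O)OC)ccc1OCc1ccccc1 | intermediate
8 | methyl (2S,3S)-2-(benzyloxy)-2-[4-(benzyloxy)-3-methoxybenzyl]-3-(hydroxymethyl)-4-[4-(benzyloxy)-3-methoxyphenyl]-4-oxobutanoate | COc1cc(C[C@@]([C@H](CO)C(=O)c2ccc(OCc3ccccc3)c(OC)c2)(OCc2ccccc2)C(=O)OC)ccc1OCc1ccccc1 | intermediate
9 | (3S,4S)-3-(benzyloxy)-4-[4-(benzyloxy)-3-methoxybenzoyl]-3-[4-(benzyloxy)-3-methoxybenzyl]oxolan-2-one | COc1cc(C[C@@]2(OCc3ccccc3)C(=O)OC[C@@H]2C(=O)c2ccc(OCc3ccccc3)c(OC)c2)ccc1OCc1ccccc1 | intermediate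
10 | (3S,4S)-3-hydroxy-4-(4-hydroxy-3-methoxybenzoyl)-3-(4-hydroxy-3-methoxybenzyl)oxolan-2-one | COc1cc(C[C@@]2(O)C(=O)OC[C@@H]2C(=O)c2ccc(O)c(OC)c2)ccc1O | target

Total step count: 6
Longest linear sequence: 6 steps (1 or 2 to 10)

Steps most likely to fail

Step 4.
- **What may go wrong:** The chiral catalyst may discriminate poorly between the two enantiotopic ring bonds. The alkylpalladium may also lose benzyloxide by β-elimination faster than it couples.
- **Fallback:** It sets out from 6 (with 1) and comes back at 7. The C–C cleavage is moved from a palladium alkoxide to a radical manifold. Compounds 6 and 1 are irradiated with blue light in the presence of 9-mesityl-10-methylacridinium perchlorate, NiBr2 (1,2-dimethoxyethane adduct), 4,4'-di-tert-butyl-2,2'-bipyridine and 2,4,6-collidine.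
- **How it works:** Oxidation of the electron-rich aryl carbinol and proton-coupled electron transfer give the alkoxy radical. Its β-scission gives the primary radical, which does not expel a β-alkoxy group. An arylnickel species captures this radical and forms the same aryl–CH2 bond. This should give the racemic keto ester F1, which is resolved by preparative chromatography on a chiral stationary phase to give 7.

Step 5.
- **What may go wrong:** The lithium enolate may eliminate benzyloxide, or it may take up a second formaldehyde unit after lactonisation.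
- **Fallback:** It sets out from 7 and comes back at 9. No free enolate is used. Me3SiOTf/Et3N in CH2Cl2 at 0 °C converts 7 to the (Z)-trimethylsilyl enol ether F2. F2 undergoes a Mukaiyama aldol reaction with aqueous formaldehyde under Sc(OTf)3 catalysis in THF/H2O to give 8. Compound 8 is lactonised with catalytic PPTS in toluene to 9. Under these acidic conditions C4 can still drift to the trans-aroyl/arylmethyl arrangement through the enol.

Step 3.
- **What may go wrong:** Benzylation may occur at the benzylic cyclobutanol oxygen or at both oxygens.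
- **Fallback:** It sets out from 4 and comes back at 6. The order of events is changed so that only one hydroxyl is free when the benzyl group is introduced. Compound 4 is silylated (Et3SiOTf, 2,6-lutidine, CH2Cl2) to the triethylsilyl ether F3. Enolate hydroxylation with LiN(iPr)2 and 2-(phenylsulfonyl)-3-phenyloxaziridine gives the hydroxy ester F4, and any ring isomers are separated at this stage. NaH/BnBr then gives the benzyl ether F5, and Bu4NF in THF releases 6.

Further compounds
F1 | step 4 | racemic methyl 2-(benzyloxy)-2-[4-(benzyloxy)-3-methoxybenzyl]-4-[4-(benzyloxy)-3-methoxyphenyl]-4-oxobutanoate | COc1cc(CC(CC(=O)c2ccc(OCc3ccccc3)c(OC)c2)(OCc2ccccc2)C(=O)OC)ccc1OCc1ccccc1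
F2 | step 5 | methyl (2S,3Z)-2-(benzyloxy)-2-[4-(benzyloxy)-3-methoxybenzyl]-4-[4-(benzyloxy)-3-methoxyphenyl]-4-(trimethylsilyloxy)but-3-enoate | COc1cc(C[C@@](/C=C(\O[Si](C)(C)C)c2ccc(OCc3ccccc3)c(OC)c2)(OCc2ccccc2)C(=O)OC)ccc1OCc1ccccc1
F3 | step 3 | methyl 3-[4-(benzyloxy)-3-methoxyphenyl]-3-(triethylsilyloxy)cyclobutane-1-carboxylate (cis/trans mixture) | COC(=O)C1CC(O[Si](CC)(CC)CC)(c2ccc(OCc3ccccc3)c(OC)c2)C1
F4 | step 3 | methyl cis-1-hydroxy-3-(triethylsilyloxy)-3-[4-(benzyloxy)-3-methoxyphenyl]cyclobutane-1-carboxylate | COC(=O)[C@]1(O)C[C@](O[Si](CC)(CC)CC)(c2ccc(OCc3ccccc3)c(OC)c2)C1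
F5 | step 3 | methyl cis-1-(benzyloxy)-3-(triethylsilyloxy)-3-[4-(benzyloxy)-3-methoxyphenyl]cyclobutane-1-carboxylate | COC(=O)[C@]1(OCc2ccccc2)C[C@](O[Si](CC)(CC)CC)(c2ccc(OCc3ccccc3)c(OC)c2)C1
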